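**Plan**

- Retrosynthesis: the two aryl–C(sp3) bonds from C8 and C6 of flavan ring A to the exocyclic methine carbons are cut first. In each arm the oxolane C2–aryl bond is cut next (aryllithium plus lactone carbonyl), then the two C–C bonds at C3 and C4 of that lactone (conjugate addition–aldol on a butenolide).
- Forward: an (S)-5-aryl butenolide is made by asymmetric reduction; a three-component Michael–aldol gives the trisubstituted lactone; two such lactones are joined to (+)-afzelechin in one operation. The oxolane rings arise afterwards by aryl addition and lactol reduction, followed by ketone unmasking and debenzylation.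
- Enabling feature: each methine carbon carries a 4-hydroxyphenyl ring (a latent p-quinone methide), and ring A of the flavan is a phloroglucinol-type ring whose C6–H and C8–H are flanked by oxygen-bearing carbons.
- Stereochemistry: C5 of the butenolide comes from transfer hydrogenation and relays to C4 and C3 (trans, trans), to the methine (face selection next to the lactone) and to the oxolane C2 (hydride to an oxocarbenium ion). The flavan centres come with afzelechin.
- Precursor design: the union is run at the lactone oxidation level, with the aryl ketone masked as a dithiane and one free phenol per arm as the activating group; these helpers are removed in steps 8 to 13.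

Key step: step 7

Assumption: (+)-afzelechin 15 is used as the purchased natural product, and the carbinol carbon of 13 and 14 is carried as both epimers because it becomes trigonal in step 7.

Step 1
Reactants: 1 4-(4-hydroxyphenyl)-4-oxobutanoic acid
Product: 2 benzyl 4-[4-(benzyloxy)phenyl]-4-oxobutanoate
Conditions: BnBr, K2CO3, DMF, rt
Reagents that add atoms: benzyl bromide, BrCc1ccccc1
Why: O-alkylation of the phenoxide and the carboxylate (Williamson ether synthesis and ester alkylation) should give the doubly benzylated keto ester; no stereocentre is formed.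

Step 2
Reactants: 2 benzyl 4-[4-(benzyloxy)phenyl]-4-oxobutanoate
Product: 4 (5S)-5-[4-(benzyloxy)phenyl]oxolan-2-one, via hydroxy ester 3 (not isolated)
Conditions: RuCl[(S,S)-TsDPEN](p-cymene) (1 mol%), HCO2H/Et3N (5:2), CH2Cl2, 30 °C; then TsOH·H2O (5 mol%), toluene, 60 °C
Reagents that add atoms: none
Why: Asymmetric transfer hydrogenation of the aryl ketone (Noyori type) with the (S,S)-catalyst should give the (S)-carbinol by aryl-versus-alkyl face discrimination, and acid-catalysed lactonisation with loss of benzyl alcohol does not touch that centre.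

Step 3
Reactants: 4 (5S)-5-[4-(benzyloxy)phenyl]oxolan-2-one
Product: 7 (5S)-5-[4-(benzyloxy)phenyl]furan-2(5H)-one, via lithium enolate 5 (not isolated), via selenide 6 (not isolated)
Conditions: LiN(iPr)2, THF, −78 °C; PhSeBr, −78 °C; then 30% H2O2, pyridine, CH2Cl2, 0 °C to rt
Reagents that add atoms: none
Why: α-Selenenylation of the lactone enolate followed by selenoxide syn-elimination should place the double bond between C3 and C4 and leave the C5 stereocentre as it is.

Step 4
Reactants: 8 2,4-bis(benzyloxy)benzaldehyde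
Product: 9 2-[2,4-bis(benzyloxy)phenyl]-1,3-dithiane
Conditions: HS(CH2)3SH, BF3·OEt2 (cat.), CH2Cl2, 0 °C
Reagents that add atoms: propane-1,3-dithiol, SCCCS
Why: Lewis-acid-catalysed dithioacetalisation turns the aldehyde into a dithiane acyl-anion equivalent (umpolung); no stereocentre is formed.

Step 5
Reactants: 9 2-[2,4-bis(benzyloxy)phenyl]-1,3-dithiane; 7 (5S)-5-[4-(benzyloxy)phenyl]furan-2(5H)-one; 10 4-[(tert-butyldimethylsilyl)oxy]benzaldehyde
Product: 13 (3R,4S,5S)-5-[4-(benzyloxy)phenyl]-4-{2-[2,4-bis(benzyloxy)phenyl]-1,3-dithian-2-yl}-3-{[4-(tert-butyldimethylsilyloxy)phenyl](hydroxy)methyl}oxolan-2-one (both carbinol epimers), via 2-lithiodithiane 11 (not isolated), via lithium enolate 12 (not isolated)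
Conditions: n-BuLi, THF, −78 to −30 °C; then 7, −78 °C; then 10, −78 °C; AcOH quench at −78 °C
Reagents that add atoms: none
Why: Tandem Michael addition–aldol reaction on a butenolide: the lithiated dithiane should add to C4 anti to the C5 aryl group and the resulting enolate should take up the aldehyde anti to the new C4 substituent, which gives the 3,4-trans-4,5-trans lactone; the carbinol centre is not controlled and need not be.

Step 6
Reactants: 13 silyl-protected aldol lactone
Product: 14 (3R,4S,5S)-5-[4-(benzyloxy)phenyl]-4-{2-[2,4-bis(benzyloxy)phenyl]-1,3-dithian-2-yl}-3-[hydroxy(4-hydroxyphenyl)methyl]oxolan-2-one (both carbinol epimers)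
Conditions: KHF2, MeOH, rt
Reagents that add atoms: none
Why: Bifluoride should cleave the aryl silyl ether selectively (phenolic desilylation) under near-neutral conditions, which uncovers the 4-hydroxybenzyl alcohol needed for quinone methide formation without retro-aldol cleavage.

Step 7
Reactants: 14 4-hydroxybenzyl alcohol lactone (2.3 equiv); 15 (+)-afzelechin, (2R,3S)-2-(4-hydroxyphenyl)-3,4-dihydro-2H-chromene-3,5,7-triol
Product: 18 (2R,3S)-6,8-bis{(S)-[(3S,4S,5S)-5-[4-(benzyloxy)phenyl]-4-{2-[2,4-bis(benzyloxy)phenyl]-1,3-dithian-2-yl}-2-oxooxolan-3-yl](4-hydroxyphenyl)methyl}-2-(4-hydroxyphenyl)-3,4-dihydro-2H-chromene-3,5,7-triol, via quinone methide 16 (not isolated), via 8-monoadduct 17 (not isolated)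
Conditions: (PhO)2P(O)OH (10 mol%), 4 Å molecular sieves, MeCN/CH2Cl2, 0 °C to rt
Reagents that add atoms: none
Why: The phosphoric acid diester should dehydrate the 4-hydroxybenzyl alcohol 14 to the neutral p-quinone methide 16, to whose exocyclic carbon ring A of 15 adds through C8 (1,6-addition, then rearomatisation of both rings) to give 17, which repeats the event at C6 with a second molecule of 16. The closest known reaction type is the Brønsted-acid-catalysed Friedel–Crafts alkylation of phloroglucinols and flavan-3-ols by quinone methides generated in situ from hydroxybenzyl alcohols, which is also the presumed biosynthetic union. No ring is closed. Each new methine centre is set by substrate control from the adjacent lactone carbon C3: A(1,3) strain should hold the C3–H bond in the plane of the quinone methide, so the arene can approach either past the flat lactone carbonyl or past C4 with its dithianyl group and the cis C5 aryl group, and approach past the carbonyl gives the (S) centre. Chemoselectivity is needed and is secured by the single free phenol per arm, since only this benzylic position can become a neutral quinone methide while benzyl protection keeps the lactone C5–O bond and the dialkoxyaryl rings quiet; regioselectivity between C6 and C8 is not needed because both are alkylated by the same electrophile, and ring B is far less nucleophilic than ring A. The union is placed at the lactone stage on purpose, because the C2 aryl group of the later oxolane would sit cis to this side chain and screen the face that has to be attacked.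

Step 8
Reactants: 18 bis-lactone adduct
Product: 19 penta-O-benzyl ether of 18 (benzyl on O5, O7 and O4' of the flavan and on both methine 4-hydroxyphenyl groups; 3-OH free)
Conditions: BnBr, Cs2CO3, DMF, rt to 40 °C
Reagents that add atoms: benzyl bromide, BrCc1ccccc1
Why: Williamson etherification of the five phenols (a carbonate base does not alkylate the secondary 3-OH) removes all acidic O–H groups but one before the organolithium step; stereocentres are not touched.

Step 9
Reactants: 20 4-bromobenzene-1,3-diol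
Product: 21 1-bromo-2,4-bis(benzyloxy)benzene
Conditions: BnBr, K2CO3, acetone, reflux
Reagents that add atoms: benzyl bromide, BrCc1ccccc1
Why: Williamson ether synthesis on both phenols gives the aryl bromide for the second dioxygenated ring.

Step 10
Reactants: 21 1-bromo-2,4-bis(benzyloxy)benzene (3.3 equiv); 19 perbenzylated bis-lactone
Product: 23 bis-lactol in which each of the two lactone carbonyl groups of 19 has become C(OH)[2,4-bis(benzyloxy)phenyl] (anomer mixture), via aryllithium 22 (not isolated)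
Conditions: 21 (3.3 equiv), n-BuLi (3.2 equiv), THF, −78 °C; then 19 (1 equiv), −78 to −40 °C; NH4Cl (aq)
Reagents that add atoms: none
Why: Bromine–lithium exchange turns 21 into aryllithium 22, two molecules of which add to 19, one to each lactone carbonyl (lactone to lactol), while a third is consumed by the free 3-OH; the tetrahedral lithium alkoxides should persist at low temperature so that only one aryl group adds per lactone, and the lactol carbon is left undefined at this point.

Step 11
Reactants: 23 bis-lactol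
Product: 24 bis-oxolane, each arm (2R,3S,4S,5S)-2-[2,4-bis(benzyloxy)phenyl]-5-[4-(benzyloxy)phenyl]-4-{2-[2,4-bis(benzyloxy)phenyl]-1,3-dithian-2-yl}oxolan-3-yl
Conditions: Et3SiH, BF3·OEt2, CH2Cl2, −78 °C
Reagents that add atoms: none
Why: Reductive deoxygenation of the lactols through 2-aryl oxocarbenium ions (ionic hydrogenation): hydride should add to the face opposite the bulky C3 diarylmethyl group, which places the new aryl group cis to it and gives the (2R) centre of the target.

Step 12
Reactants: 24 bis-oxolane bis-dithiane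
Product: 25 pentadeca-O-benzyl ether of the target (both dithianes converted into aryl ketones)
Conditions: MeI, CaCO3, MeCN/THF/H2O, 45 °C
Reagents that add atoms: water, O
Why: Alkylative hydrolysis of the dithianes (S-methylation, ionisation to the aryl-stabilised thionium ion, capture by water) should release both aryl ketones; the α-carbon of each ketone already has the more stable trans,trans arrangement and no phenol is free to be methylated.

Step 13
Reactants: 25 pentadeca-O-benzyl ether of the target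
Product: 26 target, (2R,3S)-6,8-bis{(S)-[(2R,3S,4S,5S)-4-(2,4-dihydroxybenzoyl)-2-(2,4-dihydroxyphenyl)-5-(4-hydroxyphenyl)oxolan-3-yl](4-hydroxyphenyl)methyl}-2-(4-hydroxyphenyl)-3,4-dihydro-2H-chromene-3,5,7-triol
Conditions: H2 (1 atm), Pd(OH)2/C, THF/MeOH, rt
Reagents that add atoms: none
Why: Hydrogenolysis of fifteen benzyl aryl ethers; the hindered cyclic benzylic ethers and the hydrogen-bonded 2-hydroxyaryl ketones are expected to react much more slowly, and no stereocentre is involved (25 must be freed of sulfur by-products first).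

**Compound list**

1 | 4-(4-hydroxyphenyl)-4-oxobutanoic acid | OC(=O)CCC(=O)c1ccc(O)cc1 | starting material
2 | benzyl 4-[4-(benzyloxy)phenyl]-4-oxobutanoate | O=C(CCC(=O)c1ccc(OCc2ccccc2)cc1)OCc1ccccc1 | intermediate
3 | benzyl (4S)-4-[4-(benzyloxy)phenyl]-4-hydroxybutanoate (formed in the flask) | O=C(CC[C@H](O)c1ccc(OCc2ccccc2)cc1)OCc1ccccc1 | intermediate
4 | (5S)-5-[4-(benzyloxy)phenyl]oxolan-2-one | O=C1CC[C@@H](c2ccc(OCc3ccccc3)cc2)O1 | intermediate
5 | lithium enolate of 4 (formed in the flask) | [Li]OC1=CC[C@@H](c2ccc(OCc3ccccc3)cc2)O1 | intermediate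
6 | (5S)-5-[4-(benzyloxy)phenyl]-3-(phenylselanyl)oxolan-2-one, C3 epimers (formed in the flask) | O=C1C([Se]c2ccccc2)C[C@@H](c2ccc(OCc3ccccc3)cc2)O1 | intermediate
7 | (5S)-5-[4-(benzyloxy)phenyl]furan-2(5H)-one | O=C1C=C[C@@H](c2ccc(OCc3ccccc3)cc2)O1 | intermediate
8 | 2,4-bis(benzyloxy)benzaldehyde | O=Cc1ccc(OCc2ccccc2)cc1OCc1ccccc1 | starting material
9 | 2-[2,4-bis(benzyloxy)phenyl]-1,3-dithiane | C1CSC(SC1)c1ccc(OCc2ccccc2)cc1OCc1ccccc1 | intermediate
10 | 4-[(tert-butyldimethylsilyl)oxy]benzaldehyde | O=Cc1ccc(O[Si](C)(C)C(C)(C)C)cc1 | starting material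
11 | 2-[2,4-bis(benzyloxy)phenyl]-2-lithio-1,3-dithiane (formed in the flask) | [Li]C1(SCCCS1)c1ccc(OCc2ccccc2)cc1OCc1ccccc1 | intermediate
12 | lithium enolate from conjugate addition of 11 to 7, 4,5-trans (formed in the flask) | [Li]OC1=C[C@H](C2(SCCCS2)c2ccc(OCc3ccccc3)cc2OCc2ccccc2)[C@@H](c2ccc(OCc3ccccc3)cc2)O1 | intermediate
13 | (3R,4S,5S)-5-[4-(benzyloxy)phenyl]-4-{2-[2,4-bis(benzyloxy)phenyl]-1,3-dithian-2-yl}-3-{[4-(tert-butyldimethylsilyloxy)phenyl](hydroxy)methyl}oxolan-2-one, both carbinol epimers | OC(c1ccc(O[Si](C)(C)C(C)(C)C)cc1)[C@H]1[C@H](C2(SCCCS2)c2ccc(OCc3ccccc3)cc2OCc2ccccc2)[C@@H](c2ccc(OCc3ccccc3)cc2)OC1=O | intermediate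
14 | (3R,4S,5S)-5-[4-(benzyloxy)phenyl]-4-{2-[2,4-bis(benzyloxy)phenyl]-1,3-dithian-2-yl}-3-[hydroxy(4-hydroxyphenyl)methyl]oxolan-2-one, both carbinol epimers | OC(c1ccc(O)cc1)[C@H]1[C@H](C2(SCCCS2)c2ccc(OCc3ccccc3)cc2OCc2ccccc2)[C@@H](c2ccc(OCc3ccccc3)cc2)OC1=O | intermediate
15 | (+)-afzelechin, (2R,3S)-2-(4-hydroxyphenyl)-3,4-dihydro-2H-chromene-3,5,7-triol | Oc1cc(O)c2c(c1)O[C@H](c1ccc(O)cc1)[C@@H](O)C2 | starting material
16 | p-quinone methide of 14, 4-{[(3S,4S,5S)-5-[4-(benzyloxy)phenyl]-4-{2-[2,4-bis(benzyloxy)phenyl]-1,3-dithian-2-yl}-2-oxooxolan-3-yl]methylidene}cyclohexa-2,5-dien-1-one (formed in the flask) | O=C1C=CC(C=C1)=C[C@H]1[C@H](C2(SCCCS2)c2ccc(OCc3ccccc3)cc2OCc2ccccc2)[C@@H](c2ccc(OCc3ccccc3)cc2)OC1=O | intermediate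
17 | 8-monoadduct, afzelechin carrying at C8 the (S)-(4-hydroxyphenyl)(lactone)methyl group of 18 (formed in the flask) | Oc1cc(O)c2c(c1[C@H](c1ccc(O)cc1)[C@H]1[C@H](C3(SCCCS3)c3ccc(OCc4ccccc4)cc3OCc3ccccc3)[C@@H](c3ccc(OCc4ccccc4)cc3)OC1=O)O[C@H](c1ccc(O)cc1)[C@@H](O)C2 | intermediate
18 | (2R,3S)-6,8-bis{(S)-[(3S,4S,5S)-5-[4-(benzyloxy)phenyl]-4-{2-[2,4-bis(benzyloxy)phenyl]-1,3-dithian-2-yl}-2-oxooxolan-3-yl](4-hydroxyphenyl)methyl}-2-(4-hydroxyphenyl)-3,4-dihydro-2H-chromene-3,5,7-triol | S1CCCSC1(c1ccc(OCc2ccccc2)cc1OCc1ccccc1)[C@H]1[C@H]([C@@H](c2ccc(O)cc2)c2c(O)c3c(c([C@H](c4ccc(O)cc4)[C@H]4[C@H](C5(SCCCS5)c5ccc(OCc6ccccc6)cc5OCc5ccccc5)[C@@H](c5ccc(OCc6ccccc6)cc5)OC4=O)c2O)O[C@H](c2ccc(O)cc2)[C@@H](O)C3)C(=O)O[C@@H]1c1ccc(OCc2ccccc2)cc1 | intermediate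
19 | penta-O-benzyl ether of 18 (O5, O7, O4' and both methine aryl oxygens benzylated, 3-OH free) | S1CCCSC1(c1ccc(OCc2ccccc2)cc1OCc1ccccc1)[C@H]1[C@H]([C@@H](c2ccc(OCc7ccccc7)cc2)c2c(OCc7ccccc7)c3c(c([C@H](c4ccc(OCc7ccccc7)cc4)[C@H]4[C@H](C5(SCCCS5)c5ccc(OCc6ccccc6)cc5OCc5ccccc5)[C@@H](c5ccc(OCc6ccccc6)cc5)OC4=O)c2OCc2ccccc2)O[C@H](c2ccc(OCc7ccccc7)cc2)[C@@H](O)C3)C(=O)O[C@@H]1c1ccc(OCc2ccccc2)cc1 | intermediate
20 | 4-bromobenzene-1,3-diol | Oc1ccc(Br)c(O)c1 | starting material
21 | 1-bromo-2,4-bis(benzyloxy)benzene | Brc1ccc(OCc2ccccc2)cc1OCc1ccccc1 | intermediate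
22 | [2,4-bis(benzyloxy)phenyl]lithium (formed in the flask) | [Li]c1ccc(OCc2ccccc2)cc1OCc1ccccc1 | intermediate
23 | bis-lactol, 19 with each lactone C=O replaced by C(OH)[2,4-bis(benzyloxy)phenyl], anomers, in equilibrium with the open hydroxy ketones | S1CCCSC1(c1ccc(OCc2ccccc2)cc1OCc1ccccc1)[C@H]1[C@H]([C@@H](c2ccc(OCc7ccccc7)cc2)c2c(OCc7ccccc7)c3c(c([C@H](c4ccc(OCc7ccccc7)cc4)[C@H]4[C@H](C5(SCCCS5)c5ccc(OCc6ccccc6)cc5OCc5ccccc5)[C@@H](c5ccc(OCc6ccccc6)cc5)OC4(O)c4ccc(OCc6ccccc6)cc4OCc4ccccc4)c2OCc2ccccc2)O[C@H](c2ccc(OCc7ccccc7)cc2)[C@@H](O)C3)C(O)(c2ccc(OCc7ccccc7)cc2OCc2ccccc2)O[C@@H]1c1ccc(OCc2ccccc2)cc1 | intermediate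
24 | bis-oxolane bis-dithiane, each arm (2R,3S,4S,5S)-2-[2,4-bis(benzyloxy)phenyl]-5-[4-(benzyloxy)phenyl]-4-{2-[2,4-bis(benzyloxy)phenyl]-1,3-dithian-2-yl}oxolan-3-yl on an (S)-[4-(benzyloxy)phenyl]methine at C6 and C8 of 5,7,4'-tri-O-benzylafzelechin | S1CCCSC1(c1ccc(OCc2ccccc2)cc1OCc1ccccc1)[C@H]1[C@H]([C@@H](c2ccc(OCc7ccccc7)cc2)c2c(OCc7ccccc7)c3c(c([C@H](c4ccc(OCc7ccccc7)cc4)[C@H]4[C@H](C5(SCCCS5)c5ccc(OCc6ccccc6)cc5OCc5ccccc5)[C@@H](c5ccc(OCc6ccccc6)cc5)O[C@H]4c4ccc(OCc6ccccc6)cc4OCc4ccccc4)c2OCc2ccccc2)O[C@H](c2ccc(OCc7ccccc7)cc2)[C@@H](O)C3)[C@H](c2ccc(OCc7ccccc7)cc2OCc2ccccc2)O[C@@H]1c1ccc(OCc2ccccc2)cc1 | intermediate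
25 | pentadeca-O-benzyl ether of the target (all phenols benzylated, 3-OH free) | O=C(c1ccc(OCc2ccccc2)cc1OCc1ccccc1)[C@H]1[C@H]([C@@H](c2ccc(OCc7ccccc7)cc2)c2c(OCc7ccccc7)c3c(c([C@H](c4ccc(OCc7ccccc7)cc4)[C@H]4[C@H](C(=O)c5ccc(OCc6ccccc6)cc5OCc5ccccc5)[C@@H](c5ccc(OCc6ccccc6)cc5)O[C@H]4c4ccc(OCc6ccccc6)cc4OCc4ccccc4)c2OCc2ccccc2)O[C@H](c2ccc(OCc7ccccc7)cc2)[C@@H](O)C3)[C@H](c2ccc(OCc7ccccc7)cc2OCc2ccccc2)O[C@@H]1c1ccc(OCc2ccccc2)cc1 | intermediate
26 | (2R,3S)-6,8-bis{(S)-[(2R,3S,4S,5S)-4-(2,4-dihydroxybenzoyl)-2-(2,4-dihydroxyphenyl)-5-(4-hydroxyphenyl)oxolan-3-yl](4-hydroxyphenyl)methyl}-2-(4-hydroxyphenyl)-3,4-dihydro-2H-chromene-3,5,7-triol | O=C(c1ccc(O)cc1O)[C@H]1[C@H]([C@@H](c2ccc(O)cc2)c2c(O)c3c(c([C@H](c4ccc(O)cc4)[C@H]4[C@H](C(=O)c5ccc(O)cc5O)[C@@H](c5ccc(O)cc5)O[C@H]4c4ccc(O)cc4O)c2O)O[C@H](c2ccc(O)cc2)[C@@H](O)C3)[C@H](c2ccc(O)cc2O)O[C@@H]1c1ccc(O)cc1 | target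

**Totals**

Total step count: 13. Longest linear sequence: 11 steps (steps 1, 2, 3, 5, 6, 7, 8, 10, 11, 12, 13).

**Steps most likely to fail**

Step 7. The quinone methide 16 may tautomerise to the 3-benzylidene lactone (net dehydration of 14 across the lactone α-carbon), or alkylate a dialkoxyaryl ring of a second molecule, faster than the hindered second arylation at C6. Arylation from the other face would show up as methine epimers. The fallback sets out from 13 and avoids the free quinone methide. The carbinol of 13 is converted with Cl3CCN and catalytic DBU in CH2Cl2 into the trichloroacetimidate F3. F3 is then ionised at −40 °C with catalytic TMSOTf in MeCN/CH2Cl2 in the presence of 15 (Friedel–Crafts alkylation with a benzylic trichloroacetimidate, through a silyloxy-stabilised benzylic cation at low temperature and without a basic counter-ion). This should give the bis-adduct silyl ether F4, and cleavage of its two aryl silyl ethers with KHF2 in MeOH comes back to the route at 18.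

Step 10. The aryllithium may deprotonate the hindered lactones at C3 instead of adding, or add to only one of the two carbonyl groups. The fallback sets out from 19 and changes the acyl electrophile. Aminolysis with MeNH(OMe)·HCl and AlMe3 in CH2Cl2 opens both lactones to the bis(N-methoxy-N-methylamide) diol F5. Its chelated tetrahedral adducts with aryllithium 22 (THF, −78 °C) cannot over-add and should collapse on work-up to the aryl ketones, which close onto the freed benzylic hydroxyl groups and so come back to the route at lactol 23.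

Step 5. The lithiated dithiane may remove the acidic C5–H of the butenolide (loss of the stereocentre through the 2-oxyfuran and loss of material) or add to the carbonyl group instead of C4. The fallback sets out from 9 and separates the two bond formations under non-basic conditions. Lithiation and quenching with Me3SiCl give the 2-silyl dithiane F1. Fluoride-triggered conjugate addition of F1 to 7 (CsF, DMF, 0 °C) should give, after protonation, the 4,5-trans lactone F2. A separate aldol reaction of F2 (LiN(iPr)2, THF, −78 °C, then 10) anti to the C4 substituent comes back to the route at 13.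

Further compounds
F1 | step 5 | 2-[2,4-bis(benzyloxy)phenyl]-2-(trimethylsilyl)-1,3-dithiane | C[Si](C)(C)C1(SCCCS1)c1ccc(OCc2ccccc2)cc1OCc1ccccc1
F2 | step 5 | (4S,5S)-5-[4-(benzyloxy)phenyl]-4-{2-[2,4-bis(benzyloxy)phenyl]-1,3-dithian-2-yl}oxolan-2-one | O=C1C[C@H](C2(SCCCS2)c2ccc(OCc3ccccc3)cc2OCc2ccccc2)[C@@H](c2ccc(OCc3ccccc3)cc2)O1
F3 | step 7 | trichloroacetimidate of 13 at the carbinol oxygen | N=C(OC(c1ccc(O[Si](C)(C)C(C)(C)C)cc1)[C@H]1[C@H](C2(SCCCS2)c2ccc(OCc3ccccc3)cc2OCc2ccccc2)[C@@H](c2ccc(OCc3ccccc3)cc2)OC1=O)C(Cl)(Cl)Cl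
F4 | step 7 | bis-adduct 18 with both methine 4-hydroxyphenyl groups as tert-butyldimethylsilyl ethers | S1CCCSC1(c1ccc(OCc2ccccc2)cc1OCc1ccccc1)[C@H]1[C@H]([C@@H](c2ccc(O[Si](C)(C)C(C)(C)C)cc2)c2c(O)c3c(c([C@H](c4ccc(O[Si](C)(C)C(C)(C)C)cc4)[C@H]4[C@H](C5(SCCCS5)c5ccc(OCc6ccccc6)cc5OCc5ccccc5)[C@@H](c5ccc(OCc6ccccc6)cc5)OC4=O)c2O)O[C@H](c2ccc(O)cc2)[C@@H](O)C3)C(=O)O[C@@H]1c1ccc(OCc2ccccc2)cc1
F5 | step 10 | bis(N-methoxy-N-methylamide) diol from ring opening of both lactones of 19 | S1CCCSC1(c1ccc(OCc2ccccc2)cc1OCc1ccccc1)[C@H]([C@H](O)c1ccc(OCc2ccccc2)cc1)[C@H]([C@@H](c2ccc(OCc7ccccc7)cc2)c2c(OCc7ccccc7)c3c(c([C@H](c4ccc(OCc7ccccc7)cc4)[C@H](C(=O)N(C)OC)[C@H](C5(SCCCS5)c5ccc(OCc6ccccc6)cc5OCc5ccccc5)[C@@H](c5ccc(OCc6ccccc6)cc5)O)c2OCc2ccccc2)O[C@H](c2ccc(OCc7ccccc7)cc2)[C@@H](O)C3)C(=O)N(C)OC
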